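All runs stem from a simulated flask from invented constants; the scatter is artificial.

The birch run is the grey recipe followed as far as 30.0 h, where complex with one exchanged stood at 38.1% of the charge and starting complex at 46.6%. The next run must choose between charging everything at the start and bringing one partner in late. The oak run, with half the birch strength of both partners, held 53.0% of its starting complex at 48.0 h, and birch held 51.7% at 25.0 h, so within the scatter of the readings oak took twice the time for a like loss. That is the mark of a second-order step: at fixed equivalents the loss follows time multiplied by strength.

| flask | starting complex | incoming ligand | remark | time |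
|---|---|---|---|---|
| birch | 18 mM | 1.2 equiv | run made earlier |  |
| larch | 18 mM | 0.60 equiv | run made earlier |  |
| cedar | 18 mM | 0.90 equiv | run made earlier |  |
| oak | 9 mM | 1.2 equiv | run made earlier |  |
| teal | 18 mM | 1.20 equiv (fed, over 40 h) | all else is in the flask from the start; the feed brings no volume worth counting | 50 h |
| grey | 18 mM | 1.20 equiv | everything together at the start | 50 h |
| blue | 18 mM (fed, over 40 h) | 1.20 equiv | all else is in the flask from the start; the feed brings no volume worth counting | 50 h |
| ochre | 18 mM (in portions, 5, over 40 h) | 1.20 equiv | first portion at the start, last at 40 h | 50 h |

- birch (time / h: complex with one exchanged / %, starting complex / %): 6.00: 17.9, 81.1; 12.0: 26.5, 68.8; 20.0: 31.6, 55.9; 25.0: 34.5, 51.7; 30.0: 38.1, 46.6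
- larch (time / h: complex with one exchanged / %, starting complex / %): 10.0: 11.8, 85.8; 20.0: 19.9, 76.5; 30.0: 25.2, 69.6; 40.0: 28.7, 65.8; 48.0: 30.2, 62.3
- cedar (time / h: complex with one exchanged / %, starting complex / %): 10.0: 17.1, 78.4; 20.0: 28.0, 66.1; 30.0: 33.1, 57.9; 40.0: 37.5, 51.4; 48.0: 42.4, 49.0
- oak (time / h: complex with one exchanged / %, starting complex / %): 4.00: 5.5, 92.3; 8.00: 10.4, 86.2; 15.0: 18.4, 77.5; 25.0: 25.5, 66.0; 48.0: 34.9, 53.0

(scatter of a reading: 1 percentage point)

* the flask that comes out highest in amount of complex with one exchanged, in percent of the starting complex charged, or "all alike" when all lie within 1.5 percentage points (teal / grey / blue / ochre / all alike)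
* complex with one exchanged at the end, in percent of the starting complex charged, teal
* complex with one exchanged at the end, in percent of the starting complex charged, grey
* complex with one exchanged at the end, in percent of the starting complex charged, blue
* complex with one exchanged at the end, in percent of the starting complex charged, ochre

- the numbers in the tables scatter with a standard deviation of 1 percentage point

A late charge therefore has to be counted by its mean age, the run time less the mean time of entry, which for an even feed or evenly spaced equal portions is 30.0 h. Teal, blue and ochre have the same mean age, less than grey's 50 h, so all three should end near the birch reading at that age, 38.1%. Grey should go on from that reading. Birch gained 6.5 points in its last 10.0 h, which puts grey between 44.6% if the gain halves and 51.1% if it holds. The next run is charged at the start, with feed and portions dropped.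

The forecast also chose grey, but put it lower than this reckoning, at 40% (range 37.5% to 43%), with teal 37%, blue 33.5% and ochre 32.5%, holding that “Feeding complex into excess ligand favours over-exchange, and also arrives late”.

The flasks give teal 36.7%, grey 48.9%, blue 35.0% and ochre 33.9%.

    complex with one exchanged + incoming ligand ⇌ leaving ligand + complex with two exchanged (K = 0.600, k = 0.0420 /M/min)
    starting complex + incoming ligand → leaving ligand + complex with one exchanged (k = 0.0290 /M/min)

The 40 h of addition lasts twice the 18 h half-life of starting complex by the first exchange in grey at the charged amounts. At 50 h teal, blue and ochre hold 49.3%, 50.1% and 51.1% of starting complex, beside the 46.6% read in birch at the mean age of 30.0 h, while grey holds 35.7%. A neighbour of ochre with 2.00 equiv of incoming ligand has that mean age at a higher charge of incoming ligand, worth 50.0 h of birch time, so its starting complex should stand near grey's 35.7%. It stands at 33.6%, with complex with one exchanged at 40.8% and complex with two exchanged at 25.7%.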